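**Plan**
- Retrosynthesis: remove the seven MOM ethers; cut the chalcone Cα=Cβ bond on the A-ring side chain (aldol); cut the aryl ketone bond between the carbonyl on cyclohexene C-1 and C-1 of ring B (the 2,4-dioxygenated, 3-alkenylated benzene ring) to give carboxylic acid 22 and aryl bromide 5; cut the two Diels–Alder bonds of the cyclohexene (C-1–C-2 and C-5–C-6).
- Forward: three bought benzene rings are functionalised separately; the methylcyclohexene, the only ring that is built, arises by Diels–Alder reaction of dienyl acetophenone 12 with cinnamoyl imide 19; the auxiliary is removed; acid and bromide are joined at nickel; the chalcone is completed; the MOM groups are removed.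
- Feature used by the key event: the ketone carbon between cyclohexene C-1 and ring B is an acyl carbon at the carboxylic acid level, and its partner is the one ring-B carbon ortho to O-2 and para to O-4 (C-3 carries the alkenyl chain), the site bromine enters unaided. Both ends are therefore electrophiles and are united reductively without base, so the epimerisable cis centre next to the carbonyl is kept.
- Stereochemistry: all three stereocentres come from one auxiliary-controlled endo Diels–Alder step ((S)-4-benzyloxazolidinone, aluminium chelate, Cα-Si face); the E alkenes come from Suzuki coupling (retention), Heck reaction, Knoevenagel–Doebner condensation and E1cB elimination.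

Key step: step 13

Assumption: 2-iodoresorcinol (1) and the (E)-alkenylboronic ester 3 are taken as purchasable, and I2/HIO3 iodination of resacetophenone is taken to go to C-3, between the two hydroxyl groups.

**Step 1**
Reactants: 1 2-iodobenzene-1,3-diol
Product: 2 2-iodo-1,3-bis(methoxymethoxy)benzene
Conditions: MOMCl, iPr2NEt, CH2Cl2, 0 °C to rt
Reagents that add atoms: chloromethyl methyl ether, COCCl
Why: O-alkylation of both phenols (MOM ether formation) with an amine base should proceed without touching the iodide.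

**Step 2**
Reactants: 2 2-iodo-1,3-bis(methoxymethoxy)benzene; 3 4,4,5,5-tetramethyl-2-[(E)-3-methylbut-1-en-1-yl]-1,3,2-dioxaborolane
Product: 4 1,3-bis(methoxymethoxy)-2-[(E)-3-methylbut-1-en-1-yl]benzene
Conditions: Pd(OAc)2 (3 mol %), SPhos, K3PO4, toluene–H2O, 80 °C
Reagents that add atoms: none
Why: A Suzuki–Miyaura coupling with a bulky biaryl phosphine should cope with the doubly ortho-substituted iodide and transfer the alkenyl group with retention of its E geometry.

**Step 3**
Reactants: 4 1,3-bis(methoxymethoxy)-2-[(E)-3-methylbut-1-en-1-yl]benzene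
Product: 5 1-bromo-2,4-bis(methoxymethoxy)-3-[(E)-3-methylbut-1-en-1-yl]benzene
Conditions: NBS (1.0 equiv), CH2Cl2, −20 to 0 °C, dark
Reagents that add atoms: N-bromosuccinimide, O=C1CCC(=O)N1Br
Why: Electrophilic aromatic bromination should go to the only ring position ortho to one OMOM group and para to the other (C-4 and C-6 are equivalent, C-2 is blocked), the twisted and flanked styrene-type alkene being much less nucleophilic than this ring at low temperature.

**Step 4**
Reactants: 6 1-(2,4-dihydroxyphenyl)ethanone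
Product: 7 1-(2,4-dihydroxy-3-iodophenyl)ethanone
Conditions: I2, HIO3, EtOH–H2O, 40 °C
Reagents that add atoms: iodine, II; iodic acid, OI(=O)=O
Why: Oxidative electrophilic iodination of the resorcinol ring is expected to place iodine at C-3 between the two hydroxyl groups, with all iodine used.

**Step 5**
Reactants: 7 1-(2,4-dihydroxy-3-iodophenyl)ethanone
Product: 8 1-[3-iodo-2,4-bis(methoxymethoxy)phenyl]ethanone
Conditions: NaH, MOMCl, DMF, 0 °C to rt
Reagents that add atoms: chloromethyl methyl ether, COCCl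
Why: O-alkylation of both phenoxides (MOM ether formation) should be complete, sodium hydride being needed for the chelated and flanked 2-OH.

**Step 6**
Reactants: 8 1-[3-iodo-2,4-bis(methoxymethoxy)phenyl]ethanone; 9 2-methylbut-3-en-2-ol
Product: 10 1-{3-[(E)-3-hydroxy-3-methylbut-1-en-1-yl]-2,4-bis(methoxymethoxy)phenyl}ethanone
Conditions: Pd(OAc)2 (5 mol %), Bu4NCl, NaHCO3, DMF, 80 °C
Reagents that add atoms: none
Why: In this Heck reaction, syn insertion of the terminal alkene and syn β-hydride elimination (the carbinol carbon has no hydrogen) should give the E allylic alcohol only.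

**Step 7**
Reactants: 10 1-{3-[(E)-3-hydroxy-3-methylbut-1-en-1-yl]-2,4-bis(methoxymethoxy)phenyl}ethanone
Product: 12 1-{2,4-bis(methoxymethoxy)-3-[(E)-3-methylbuta-1,3-dien-1-yl]phenyl}ethanone, via tertiary mesylate 11 (not isolated)
Conditions: MsCl, Et3N, CH2Cl2, 0 °C to rt
Reagents that add atoms: none
Why: Mesylation of the tertiary allylic alcohol and elimination in the same flask (dehydration) should give the conjugated diene while the E geometry of the aryl-bearing double bond is kept.

**Step 8**
Reactants: 13 2,4-dihydroxybenzaldehyde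
Product: 14 2,4-bis(methoxymethoxy)benzaldehyde
Conditions: MOMCl, iPr2NEt, CH2Cl2, 0 °C to reflux
Reagents that add atoms: chloromethyl methyl ether, COCCl
Why: MOM ether formation on both phenols masks them for the Lewis acid, nickel and enolate steps ahead.

**Step 9**
Reactants: 14 2,4-bis(methoxymethoxy)benzaldehyde; 15 malonic acid
Product: 16 (E)-3-[2,4-bis(methoxymethoxy)phenyl]prop-2-enoic acid
Conditions: pyridine, piperidine (cat.), 95 °C; cold dilute HCl to pH 3
Reagents that add atoms: none
Why: Knoevenagel–Doebner condensation with decarboxylation should give the E cinnamic acid under basic conditions that MOM ethers tolerate.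

**Step 10**
Reactants: 16 (E)-3-[2,4-bis(methoxymethoxy)phenyl]prop-2-enoic acid; 17 (4S)-4-benzyl-1,3-oxazolidin-2-one
Product: 19 (4S)-4-benzyl-3-{(E)-3-[2,4-bis(methoxymethoxy)phenyl]prop-2-enoyl}-1,3-oxazolidin-2-one, via mixed pivalic anhydride 18 (not isolated)
Conditions: PivCl, Et3N, THF, −20 °C; then 17, LiCl, −20 °C to rt
Reagents that add atoms: none
Why: N-Acylation of the oxazolidinone through the mixed anhydride should occur at the less hindered cinnamoyl carbonyl, the auxiliary stereocentre not being involved.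

**Step 11**
Reactants: 19 (4S)-4-benzyl-3-{(E)-3-[2,4-bis(methoxymethoxy)phenyl]prop-2-enoyl}-1,3-oxazolidin-2-one; 12 1-{2,4-bis(methoxymethoxy)-3-[(E)-3-methylbuta-1,3-dien-1-yl]phenyl}ethanone
Product: 20 (4S)-4-benzyl-3-{[(1R,2S,6S)-2-[3-acetyl-2,6-bis(methoxymethoxy)phenyl]-6-[2,4-bis(methoxymethoxy)phenyl]-4-methylcyclohex-3-en-1-yl]carbonyl}-1,3-oxazolidin-2-one
Conditions: Et2AlCl (3 equiv), CH2Cl2, −40 to 0 °C
Reagents that add atoms: none
Why: In this oxazolidinone-auxiliary-controlled, Lewis acid-promoted Diels–Alder reaction the benzyl group covers the Cα-Re face of the aluminium-chelated s-cis imide, so the diene should add to the Cα-Si face in the carbonyl-endo mode with its aryl-bearing terminus bonding to Cα (ortho/para rule), which sets C-1 (R), C-2 (S, aryl cis to the acyl group) and C-6 (S, trans, from the E dienophile) at once.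

**Step 12**
Reactants: 20 (4S)-4-benzyl-3-{[(1R,2S,6S)-2-[3-acetyl-2,6-bis(methoxymethoxy)phenyl]-6-[2,4-bis(methoxymethoxy)phenyl]-4-methylcyclohex-3-en-1-yl]carbonyl}-1,3-oxazolidin-2-one
Product: 22 (1R,2S,6S)-2-[3-acetyl-2,6-bis(methoxymethoxy)phenyl]-6-[2,4-bis(methoxymethoxy)phenyl]-4-methylcyclohex-3-ene-1-carboxylic acid, via peroxy acid 21 (not isolated)
Conditions: LiOH, H2O2, THF–H2O, 0 °C; then aq Na2SO3; 1 M HCl to pH 4 at 0 °C
Reagents that add atoms: hydrogen peroxide, OO
Why: Hydroperoxide cleavage of the imide (auxiliary removal) should attack the exocyclic carbonyl at 0 °C without enolising C-1, sulfite then reduces the peroxy acid, and the ketone, alkene and MOM ethers are inert.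

**Step 13**
Reactants: 22 (1R,2S,6S)-2-[3-acetyl-2,6-bis(methoxymethoxy)phenyl]-6-[2,4-bis(methoxymethoxy)phenyl]-4-methylcyclohex-3-ene-1-carboxylic acid; 5 1-bromo-2,4-bis(methoxymethoxy)-3-[(E)-3-methylbut-1-en-1-yl]benzene
Product: 24 {(1R,2S,6S)-2-[3-acetyl-2,6-bis(methoxymethoxy)phenyl]-6-[2,4-bis(methoxymethoxy)phenyl]-4-methylcyclohex-3-en-1-yl}{2,4-bis(methoxymethoxy)-3-[(E)-3-methylbut-1-en-1-yl]phenyl}methanone, via N-acylimidazole 23 (not isolated)
Conditions: CDI (1.2 equiv), DMA, rt; then 5 (1.5 equiv), NiBr2·dme (10 mol %), 4,4′-di-tert-butyl-2,2′-bipyridine (12 mol %), Zn (3 equiv), MgCl2 (1.5 equiv), 30 °C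
Reagents that add atoms: none
Why: The acid is converted in the flask into N-acylimidazole 23; the bipyridine–nickel(0) complex inserts into the C–Br bond of 5, zinc reduces the arylnickel(II) bromide to arylnickel(I), this takes up the acyl group of 23 (activated by MgCl2 at the imidazole nitrogen) to give an aryl(acyl)nickel(III) species, and reductive elimination forms the C(=O)–C(aryl) bond while zinc returns nickel to the cycle. The closest known reaction type is the nickel-catalysed reductive cross-electrophile coupling of aryl halides with carboxylic acids activated in situ as acylimidazoles, anhydrides or thioesters, which unites two electrophilic carbons without a preformed organometallic. No ring is closed and no stereocentre is created; the task is to keep the three existing ones. The step needs cross- over homo-coupling, site fidelity on ring B and retention at cyclohexene C-1: the first should be secured by the different ways the partners meet nickel (C(sp2)–Br by oxidative addition to nickel(0), the acyl donor only at the reduced arylnickel stage) and by an excess of 5, the second by the bromine, which marks the single ring carbon ortho to O-2 and para to O-4, and the third by the absence of base, so that the hindered α-C–H next to the cis aryl group is never enolised. The aryl methyl ketone, the MOM acetals and both alkenes should be inert to zinc and bipyridine–nickel at 30 °C, where decarbonylation of the acylnickel is also slow.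

**Step 14**
Reactants: 24 {(1R,2S,6S)-2-[3-acetyl-2,6-bis(methoxymethoxy)phenyl]-6-[2,4-bis(methoxymethoxy)phenyl]-4-methylcyclohex-3-en-1-yl}{2,4-bis(methoxymethoxy)-3-[(E)-3-methylbut-1-en-1-yl]phenyl}methanone; 25 4-(methoxymethoxy)benzaldehyde
Product: 28 heptakis(methoxymethyl) ether of the target, via aldol adduct 26 (not isolated), via benzylic mesylate 27 (not isolated)
Conditions: LiHMDS (1.05 equiv), THF, −78 °C; 25; then MsCl, Et3N, −78 °C to rt
Reagents that add atoms: none
Why: Kinetic deprotonation should take the unhindered methyl ketone and not the tertiary, flanked α-C–H of the other ketone (so C-1 is not epimerised), the lithium enolate adds to the aldehyde (directed aldol addition), and mesylation with E1cB elimination gives the E chalcone, the transient carbinol centre of 26 and 27 needing no control.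

**Step 15**
Reactants: 28 heptakis(methoxymethyl) ether of the target
Product: 29 [(1R,2S,6S)-2-{2,6-dihydroxy-3-[(E)-3-(4-hydroxyphenyl)prop-2-enoyl]phenyl}-6-(2,4-dihydroxyphenyl)-4-methylcyclohex-3-en-1-yl]{2,4-dihydroxy-3-[(E)-3-methylbut-1-en-1-yl]phenyl}methanone
Conditions: 3 M aq HCl, MeOH–THF, 40 °C
Reagents that add atoms: none
Why: Acid-catalysed acetal solvolysis (global MOM removal) should free the seven phenols, the hydrogen-bonded 2′-hydroxychalcone and aryl ketones being the stable forms, and no stereocentre is touched.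

**Compound list**
1 | 2-iodobenzene-1,3-diol (2-iodoresorcinol) | Oc1cccc(O)c1I | starting material
2 | 2-iodo-1,3-bis(methoxymethoxy)benzene | COCOc1cccc(OCOC)c1I | intermediate
3 | 4,4,5,5-tetramethyl-2-[(E)-3-methylbut-1-en-1-yl]-1,3,2-dioxaborolane | CC(C)/C=C/B1OC(C)(C)C(C)(C)O1 | starting material
4 | 1,3-bis(methoxymethoxy)-2-[(E)-3-methylbut-1-en-1-yl]benzene | COCOc1cccc(OCOC)c1/C=C/C(C)C | intermediate
5 | 1-bromo-2,4-bis(methoxymethoxy)-3-[(E)-3-methylbut-1-en-1-yl]benzene | COCOc1ccc(Br)c(OCOC)c1/C=C/C(C)C | intermediate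
6 | 1-(2,4-dihydroxyphenyl)ethanone | CC(=O)c1ccc(O)cc1O | starting material
7 | 1-(2,4-dihydroxy-3-iodophenyl)ethanone | CC(=O)c1ccc(O)c(I)c1O | intermediate
8 | 1-[3-iodo-2,4-bis(methoxymethoxy)phenyl]ethanone | CC(=O)c1ccc(OCOC)c(I)c1OCOC | intermediate
9 | 2-methylbut-3-en-2-ol | CC(C)(O)C=C | starting material
10 | 1-{3-[(E)-3-hydroxy-3-methylbut-1-en-1-yl]-2,4-bis(methoxymethoxy)phenyl}ethanone | CC(=O)c1ccc(OCOC)c(/C=C/C(C)(C)O)c1OCOC | intermediate
11 | (E)-4-[3-acetyl-2,6-bis(methoxymethoxy)phenyl]-2-methylbut-3-en-2-yl methanesulfonate (not isolated) | CC(=O)c1ccc(OCOC)c(/C=C/C(C)(C)OS(C)(=O)=O)c1OCOC | intermediate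
12 | 1-{2,4-bis(methoxymethoxy)-3-[(E)-3-methylbuta-1,3-dien-1-yl]phenyl}ethanone | CC(=O)c1ccc(OCOC)c(/C=C/C(C)=C)c1OCOC | intermediate
13 | 2,4-dihydroxybenzaldehyde | O=Cc1ccc(O)cc1O | starting material
14 | 2,4-bis(methoxymethoxy)benzaldehyde | COCOc1ccc(C=O)c(OCOC)c1 | intermediate
15 | malonic acid | OC(=O)CC(=O)O | starting material
16 | (E)-3-[2,4-bis(methoxymethoxy)phenyl]prop-2-enoic acid | COCOc1ccc(/C=C/C(=O)O)c(OCOC)c1 | intermediate
17 | (4S)-4-benzyl-1,3-oxazolidin-2-one | O=C1N[C@@H](Cc2ccccc2)CO1 | starting material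
18 | mixed anhydride of 16 with pivalic acid (not isolated) | COCOc1ccc(/C=C/C(=O)OC(=O)C(C)(C)C)c(OCOC)c1 | intermediate
19 | (4S)-4-benzyl-3-{(E)-3-[2,4-bis(methoxymethoxy)phenyl]prop-2-enoyl}-1,3-oxazolidin-2-one | COCOc1ccc(/C=C/C(=O)N2[C@@H](Cc3ccccc3)COC2=O)c(OCOC)c1 | intermediate
20 | (4S)-4-benzyl-3-{[(1R,2S,6S)-2-[3-acetyl-2,6-bis(methoxymethoxy)phenyl]-6-[2,4-bis(methoxymethoxy)phenyl]-4-methylcyclohex-3-en-1-yl]carbonyl}-1,3-oxazolidin-2-one | CC1=C[C@H](c2c(OCOC)ccc(C(C)=O)c2OCOC)[C@H](C(=O)N2[C@@H](Cc3ccccc3)COC2=O)[C@@H](c2ccc(OCOC)cc2OCOC)C1 | intermediate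
21 | (1R,2S,6S)-2-[3-acetyl-2,6-bis(methoxymethoxy)phenyl]-6-[2,4-bis(methoxymethoxy)phenyl]-4-methylcyclohex-3-ene-1-carboperoxoic acid (not isolated) | CC1=C[C@H](c2c(OCOC)ccc(C(C)=O)c2OCOC)[C@H](C(=O)OO)[C@@H](c2ccc(OCOC)cc2OCOC)C1 | intermediate
22 | (1R,2S,6S)-2-[3-acetyl-2,6-bis(methoxymethoxy)phenyl]-6-[2,4-bis(methoxymethoxy)phenyl]-4-methylcyclohex-3-ene-1-carboxylic acid | CC1=C[C@H](c2c(OCOC)ccc(C(C)=O)c2OCOC)[C@H](C(=O)O)[C@@H](c2ccc(OCOC)cc2OCOC)C1 | intermediate
23 | 1-{[(1R,2S,6S)-2-[3-acetyl-2,6-bis(methoxymethoxy)phenyl]-6-[2,4-bis(methoxymethoxy)phenyl]-4-methylcyclohex-3-en-1-yl]carbonyl}imidazole (not isolated) | CC1=C[C@H](c2c(OCOC)ccc(C(C)=O)c2OCOC)[C@H](C(=O)n2ccnc2)[C@@H](c2ccc(OCOC)cc2OCOC)C1 | intermediate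
24 | {(1R,2S,6S)-2-[3-acetyl-2,6-bis(methoxymethoxy)phenyl]-6-[2,4-bis(methoxymethoxy)phenyl]-4-methylcyclohex-3-en-1-yl}{2,4-bis(methoxymethoxy)-3-[(E)-3-methylbut-1-en-1-yl]phenyl}methanone | CC1=C[C@H](c2c(OCOC)ccc(C(C)=O)c2OCOC)[C@H](C(=O)c2ccc(OCOC)c(/C=C/C(C)C)c2OCOC)[C@@H](c2ccc(OCOC)cc2OCOC)C1 | intermediate
25 | 4-(methoxymethoxy)benzaldehyde | COCOc1ccc(C=O)cc1 | starting material
26 | aldol adduct of 24 with 25: β-hydroxy ketone on the A-ring acyl chain, carbinol centre as a mixture (not isolated) | CC1=C[C@H](c2c(OCOC)ccc(C(=O)CC(O)c3ccc(OCOC)cc3)c2OCOC)[C@H](C(=O)c2ccc(OCOC)c(/C=C/C(C)C)c2OCOC)[C@@H](c2ccc(OCOC)cc2OCOC)C1 | intermediate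
27 | methanesulfonate of 26 at the benzylic carbinol (not isolated) | CC1=C[C@H](c2c(OCOC)ccc(C(=O)CC(OS(C)(=O)=O)c3ccc(OCOC)cc3)c2OCOC)[C@H](C(=O)c2ccc(OCOC)c(/C=C/C(C)C)c2OCOC)[C@@H](c2ccc(OCOC)cc2OCOC)C1 | intermediate
28 | heptakis(methoxymethyl) ether of the target (all seven phenols as OMOM, E chalcone in place) | CC1=C[C@H](c2c(OCOC)ccc(C(=O)/C=C/c3ccc(OCOC)cc3)c2OCOC)[C@H](C(=O)c2ccc(OCOC)c(/C=C/C(C)C)c2OCOC)[C@@H](c2ccc(OCOC)cc2OCOC)C1 | intermediate
29 | [(1R,2S,6S)-2-{2,6-dihydroxy-3-[(E)-3-(4-hydroxyphenyl)prop-2-enoyl]phenyl}-6-(2,4-dihydroxyphenyl)-4-methylcyclohex-3-en-1-yl]{2,4-dihydroxy-3-[(E)-3-methylbut-1-en-1-yl]phenyl}methanone | CC1=C[C@H](c2c(O)ccc(C(=O)/C=C/c3ccc(O)cc3)c2O)[C@H](C(=O)c2ccc(O)c(/C=C/C(C)C)c2O)[C@@H](c2ccc(O)cc2O)C1 | target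

**Step count and risks**
Total steps: 15. Longest linear sequence: 9 steps (steps 4 to 7 and 11 to 15, from 6).

Steps most likely to fail:

1. Step 13. Acyl transfer from the hindered N-acylimidazole to arylnickel may be slow, so that reductive homocoupling or protodehalogenation of the bromide and decarbonylation of the acylnickel take over.
 Fallback: it sets out from 22 and 5 and comes back at 24. Acid 22 is condensed with 4-methylbenzenethiol (DCC, DMAP, CH2Cl2) to the S-(4-methylphenyl) thioester F1. Bromide 5 is converted by bromine–lithium exchange (n-BuLi, THF, −78 °C), triisopropyl borate and mild hydrolysis into the arylboronic acid F2. A Liebeskind–Srogl coupling of the two (Pd2(dba)3, tri(2-furyl)phosphine, copper(I) thiophene-2-carboxylate, THF, 50 °C) is neutral and base-free and should give 24 without epimerisation.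

2. Step 11. The donor-substituted cinnamoyl imide may react too slowly with the hindered diene, leaving room for Lewis acid-induced diene oligomerisation, loss of the chelating ortho MOM group or ethyl transfer, and the endo/exo and facial selectivity may be eroded.
 Fallback: it sets out from 14 and 12 and comes back at 22. Aldehyde 14 is homologated with (triphenylphosphoranylidene)acetaldehyde (toluene, 80 °C) to the enal F3. An iminium-catalysed Diels–Alder reaction of the enal with 12, using a salt of (5S)-5-benzyl-2,2,3-trimethylimidazolidin-4-one (20 mol %) in wet MeCN at rt, should give the endo carbaldehyde F4. The benzyl group of this catalyst covers the same Re face as the auxiliary does, and no Lewis acid is present. Pinnick oxidation (NaClO2, NaH2PO4, 2-methylbut-2-ene, t-BuOH–H2O) then gives 22.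

3. Step 15. During the sevenfold acetal cleavage the acid may add methanol or a phenol OH across the styrene-type or ring alkene, cyclise the 2′-hydroxychalcone to a flavanone, or ketalise the ketone.
 Fallback: it sets out from 28 and comes back at 29. Treatment with TMSOTf and 2,2′-bipyridyl (CH2Cl2, 0 °C to rt) exchanges the aryl MOM ethers for silyl ethers under non-protic conditions and should give the heptakis(trimethylsilyl) ether F5. Its hydrolysis with water–methanol at rt frees 29 without strong acid.

**Further compounds**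
F1 | step 13 | S-(4-methylphenyl) (1R,2S,6S)-2-[3-acetyl-2,6-bis(methoxymethoxy)phenyl]-6-[2,4-bis(methoxymethoxy)phenyl]-4-methylcyclohex-3-ene-1-carbothioate | CC1=C[C@H](c2c(OCOC)ccc(C(C)=O)c2OCOC)[C@H](C(=O)Sc2ccc(C)cc2)[C@@H](c2ccc(OCOC)cc2OCOC)C1
F2 | step 13 | {2,4-bis(methoxymethoxy)-3-[(E)-3-methylbut-1-en-1-yl]phenyl}boronic acid | OB(O)c1ccc(OCOC)c(/C=C/C(C)C)c1OCOC
F3 | step 11 | (E)-3-[2,4-bis(methoxymethoxy)phenyl]prop-2-enal | COCOc1ccc(/C=C/C=O)c(OCOC)c1
F4 | step 11 | (1R,2S,6S)-2-[3-acetyl-2,6-bis(methoxymethoxy)phenyl]-6-[2,4-bis(methoxymethoxy)phenyl]-4-methylcyclohex-3-ene-1-carbaldehyde | CC1=C[C@H](c2c(OCOC)ccc(C(C)=O)c2OCOC)[C@H](C=O)[C@@H](c2ccc(OCOC)cc2OCOC)C1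
F5 | step 15 | heptakis(trimethylsilyl) ether of 29 | CC1=C[C@H](c2c(O[Si](C)(C)C)ccc(C(=O)/C=C/c3ccc(O[Si](C)(C)C)cc3)c2O[Si](C)(C)C)[C@H](C(=O)c2ccc(O[Si](C)(C)C)c(/C=C/C(C)C)c2O[Si](C)(C)C)[C@@H](c2ccc(O[Si](C)(C)C)cc2O[Si](C)(C)C)C1
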